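**Retrosynthetic overview**
1. Target 13 ⇐ hydrogenolysis of the 7,3'-di-O-benzyl ether 12. The C8–OH of 12 ⇐ Elbs persulfate oxidation para to the 5-OH of 10, at the only free A-ring position.
2. 5-OH of 10 ⇐ chelation-controlled removal of the peri benzyl group of tri-O-benzyl isoflavone 9.
3. Pyranone ring C, the only ring formed, ⇐ Tl(III) oxidative 1,2-aryl migration and cyclisation of 2'-hydroxychalcone 7. Rings A and B are bought.
4. Chalcone 7 ⇐ Claisen–Schmidt condensation of acetophenone 4 with aldehyde 6 (from 5).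
5. Acetophenone 4 (6-OMe placed unambiguously) ⇐ Elbs oxidation of phloroacetophenone dibenzyl ether 1, then selective O-methylation.

Assumption: the target has no stereocentre, so "single enantiomer" means the one achiral compound drawn; compounds 1 and 5 are taken as catalogue chemicals.

**Step 1**
Reactants: 1 1-[2,4-bis(benzyloxy)-6-hydroxyphenyl]ethan-1-one
Product: 3 1-[2,4-bis(benzyloxy)-3,6-dihydroxyphenyl]ethan-1-one, via aryl potassium sulfate 2 (not isolated)
Conditions: K2S2O8, aq. KOH, pyridine, 15–20 °C, 24 h; then aq. HCl, Na2SO3 (cat.), 85 °C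
Reagents that add atoms: potassium peroxydisulfate, [K+].[K+].[O-]S(=O)(=O)OOS(=O)(=O)[O-]
Why: Elbs persulfate oxidation, in which the phenoxide attacks peroxydisulfate through the carbon para to its only free OH (C3, between the two benzyloxy groups) to give sulfate 2, which acid hydrolyses to the hydroquinone.

**Step 2**
Reactants: 3 1-[2,4-bis(benzyloxy)-3,6-dihydroxyphenyl]ethan-1-one
Product: 4 1-[2,4-bis(benzyloxy)-6-hydroxy-3-methoxyphenyl]ethan-1-one
Conditions: MeI (1.1 equiv), K2CO3, acetone, reflux, N2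
Reagents that add atoms: iodomethane, CI
Why: Williamson etherification that is selective because the 6-OH is hydrogen-bonded to the acetyl carbonyl and is far less nucleophilic than the free 3-OH.

**Step 3**
Reactants: 5 3-hydroxy-4,5-dimethoxybenzaldehyde
Product: 6 3-(benzyloxy)-4,5-dimethoxybenzaldehyde
Conditions: BnBr, K2CO3, DMF, 60 °C
Reagents that add atoms: benzyl bromide, BrCc1ccccc1
Why: Williamson benzylation of the single phenol, masking it against Tl(III) and persulfate later.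

**Step 4**
Reactants: 4 1-[2,4-bis(benzyloxy)-6-hydroxy-3-methoxyphenyl]ethan-1-one; 6 3-(benzyloxy)-4,5-dimethoxybenzaldehyde
Product: 7 (E)-1-[2,4-bis(benzyloxy)-6-hydroxy-3-methoxyphenyl]-3-[3-(benzyloxy)-4,5-dimethoxyphenyl]prop-2-en-1-one
Conditions: 50% aq. KOH, EtOH, rt, 48 h
Reagents that add atoms: none
Why: Claisen–Schmidt aldol condensation of the methyl ketone enolate with the non-enolisable aldehyde, where E1cB dehydration gives the thermodynamically favoured E-enone.

**Step 5**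
Reactants: 7 (E)-1-[2,4-bis(benzyloxy)-6-hydroxy-3-methoxyphenyl]-3-[3-(benzyloxy)-4,5-dimethoxyphenyl]prop-2-en-1-one
Product: 9 5,7-bis(benzyloxy)-3-[3-(benzyloxy)-4,5-dimethoxyphenyl]-6-methoxy-4H-chromen-4-one, via racemic dimethyl acetal 8 (not isolated)
Conditions: Tl(NO3)3·3H2O (1.1 equiv), MeOH, rt; then 10% aq. HCl, reflux
Reagents that add atoms: none
Why: Thallium(III)-mediated oxidative rearrangement (McKillop–Taylor), in which the electron-rich para-methoxy B ring shifts 1,2 to give acetal 8 with the solvent methanol; its racemic stereocentre is erased when the free 6'-OH closes onto the unmasked aldehyde and methanol is lost.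

**Step 6**
Reactants: 9 5,7-bis(benzyloxy)-3-[3-(benzyloxy)-4,5-dimethoxyphenyl]-6-methoxy-4H-chromen-4-one
Product: 10 7-(benzyloxy)-3-[3-(benzyloxy)-4,5-dimethoxyphenyl]-5-hydroxy-6-methoxy-4H-chromen-4-one
Conditions: MgBr2·OEt2 (3 equiv), toluene–Et2O, 80 °C; aq. work-up
Reagents that add atoms: none
Why: Chelation-controlled Lewis-acid ether cleavage, where Mg bridges the C4 carbonyl and the peri 5-oxygen so that bromide removes only that benzyl group and the 7- and 3'-benzyl ethers and all methyl ethers remain.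

**Step 7**
Reactants: 10 7-(benzyloxy)-3-[3-(benzyloxy)-4,5-dimethoxyphenyl]-5-hydroxy-6-methoxy-4H-chromen-4-one
Product: 12 7-(benzyloxy)-3-[3-(benzyloxy)-4,5-dimethoxyphenyl]-5,8-dihydroxy-6-methoxy-4H-chromen-4-one, via C8 potassium sulfate 11 (not isolated)
Conditions: K2S2O8, aq. KOH, pyridine, 15–20 °C, 24 h; then aq. HCl, Na2SO3 (cat.), 80 °C
Reagents that add atoms: potassium peroxydisulfate, [K+].[K+].[O-]S(=O)(=O)OOS(=O)(=O)[O-]
Why: Elbs persulfate oxidation, in which the 5-phenoxide (the only free phenol) directs sulfation to its para carbon C8, the sole unsubstituted A-ring position, and acid hydrolysis of 11 frees the 8-OH.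

**Step 8**
Reactants: 12 7-(benzyloxy)-3-[3-(benzyloxy)-4,5-dimethoxyphenyl]-5,8-dihydroxy-6-methoxy-4H-chromen-4-one
Product: 13 5,7,8-trihydroxy-3-(3-hydroxy-4,5-dimethoxyphenyl)-6-methoxy-4H-chromen-4-one (target)
Conditions: H2 (1 atm), 10% Pd/C, EtOAc–MeOH, rt, work-up under N2
Reagents that add atoms: none
Why: Catalytic hydrogenolysis of the two benzyl aryl ethers, which leaves the methyl ethers and, when stopped at full debenzylation, the chromone C2=C3 bond untouched, and also reduces back any 5,8-quinone formed by air.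

**Compound list**
1 | 1-[2,4-bis(benzyloxy)-6-hydroxyphenyl]ethan-1-one | CC(=O)c1c(O)cc(OCc2ccccc2)cc1OCc1ccccc1 | starting material
2 | potassium 3-acetyl-2,6-bis(benzyloxy)-4-hydroxyphenyl sulfate | CC(=O)c1c(O)cc(OCc2ccccc2)c(OS(=O)(=O)[O-])c1OCc1ccccc1.[K+] | intermediate
3 | 1-[2,4-bis(benzyloxy)-3,6-dihydroxyphenyl]ethan-1-one | CC(=O)c1c(O)cc(OCc2ccccc2)c(O)c1OCc1ccccc1 | intermediate
4 | 1-[2,4-bis(benzyloxy)-6-hydroxy-3-methoxyphenyl]ethan-1-one | CC(=O)c1c(O)cc(OCc2ccccc2)c(OC)c1OCc1ccccc1 | intermediate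
5 | 3-hydroxy-4,5-dimethoxybenzaldehyde | COc1cc(C=O)cc(O)c1OC | starting material
6 | 3-(benzyloxy)-4,5-dimethoxybenzaldehyde | COc1cc(C=O)cc(OCc2ccccc2)c1OC | intermediate
7 | (E)-1-[2,4-bis(benzyloxy)-6-hydroxy-3-methoxyphenyl]-3-[3-(benzyloxy)-4,5-dimethoxyphenyl]prop-2-en-1-one | COc1cc(/C=C/C(=O)c2c(O)cc(OCc3ccccc3)c(OC)c2OCc2ccccc2)cc(OCc2ccccc2)c1OC | intermediate
8 | rac-1-[2,4-bis(benzyloxy)-6-hydroxy-3-methoxyphenyl]-2-[3-(benzyloxy)-4,5-dimethoxyphenyl]-3,3-dimethoxypropan-1-one (racemic, one transient stereocentre) | COC(OC)C(c1cc(OC)c(OC)c(OCc2ccccc2)c1)C(=O)c1c(O)cc(OCc2ccccc2)c(OC)c1OCc1ccccc1 | intermediate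
9 | 5,7-bis(benzyloxy)-3-[3-(benzyloxy)-4,5-dimethoxyphenyl]-6-methoxy-4H-chromen-4-one | COc1cc(-c2coc3cc(OCc4ccccc4)c(OC)c(OCc4ccccc4)c3c2=O)cc(OCc2ccccc2)c1OC | intermediate
10 | 7-(benzyloxy)-3-[3-(benzyloxy)-4,5-dimethoxyphenyl]-5-hydroxy-6-methoxy-4H-chromen-4-one | COc1cc(-c2coc3cc(OCc4ccccc4)c(OC)c(O)c3c2=O)cc(OCc2ccccc2)c1OC | intermediate
11 | potassium 7-(benzyloxy)-3-[3-(benzyloxy)-4,5-dimethoxyphenyl]-5-hydroxy-6-methoxy-4-oxo-4H-chromen-8-yl sulfate | COc1cc(-c2coc3c(OS(=O)(=O)[O-])c(OCc4ccccc4)c(OC)c(O)c3c2=O)cc(OCc2ccccc2)c1OC.[K+] | intermediate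
12 | 7-(benzyloxy)-3-[3-(benzyloxy)-4,5-dimethoxyphenyl]-5,8-dihydroxy-6-methoxy-4H-chromen-4-one | COc1cc(-c2coc3c(O)c(OCc4ccccc4)c(OC)c(O)c3c2=O)cc(OCc2ccccc2)c1OC | intermediate
13 | 5,7,8-trihydroxy-3-(3-hydroxy-4,5-dimethoxyphenyl)-6-methoxy-4H-chromen-4-one (5,7,8,3'-tetrahydroxy-6,4',5'-trimethoxyisoflavone, achiral) | COc1cc(-c2coc3c(O)c(O)c(OC)c(O)c3c2=O)cc(O)c1OC | target

**Totals**
Total step count: 8. Longest linear sequence: 7 steps (1 → 3 → 4 → 7 → 9 → 10 → 12 → 13; step 3 is the side branch).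

**Three steps most likely to fail, with fallbacks**

Step 7 is the riskiest. Elbs oxidations are low-yielding, 10 is poorly soluble in aqueous alkali, and the pyranone can open in base. The fallback sets out from 10 and replaces persulfate chemistry by halogenation, borylation and oxidation. NIS in DMF at rt iodinates the only free, strongly activated A-ring carbon to give 7-(benzyloxy)-3-[3-(benzyloxy)-4,5-dimethoxyphenyl]-5-hydroxy-8-iodo-6-methoxy-4H-chromen-4-one F1. Miyaura borylation (B2pin2, Pd(dppf)Cl2, KOAc, dioxane, 80 °C) then gives 7-(benzyloxy)-3-[3-(benzyloxy)-4,5-dimethoxyphenyl]-5-hydroxy-6-methoxy-8-(4,4,5,5-tetramethyl-1,3,2-dioxaborolan-2-yl)-4H-chromen-4-one F2. Mild oxidation (NaBO3·4H2O, THF–H2O, rt) converts the C–B bond to C–OH and comes back to the route at 12.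

Step 5 is next. The Tl(III) rearrangement can give aurone or over-oxidation products with a free 2'-OH and a hindered, electron-rich ketone, and thallium is toxic. The fallback sets out from 7 and goes through a flavanone instead of an acetal. NaOAc in refluxing EtOH closes the chalcone by oxa-Michael addition to rac-5,7-bis(benzyloxy)-2-[3-(benzyloxy)-4,5-dimethoxyphenyl]-6-methoxy-2,3-dihydro-4H-chromen-4-one F3. Hydroxy(tosyloxy)iodobenzene in refluxing MeCN then effects the hypervalent-iodine 2,3-aryl migration with loss of two hydrogens and comes back to the route at 9.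

Step 1 is third. The Elbs oxidation of a water-insoluble, chelated phenol often stalls at low conversion. The fallback sets out from 1 and uses a quinone route. Teuber oxidation with Fremy's salt (potassium nitrosodisulfonate, KH2PO4, aqueous acetone, rt) gives 2-acetyl-3,5-bis(benzyloxy)cyclohexa-2,5-diene-1,4-dione F4. Reduction with aqueous Na2S2O4 in EtOAc comes back to the route at 3.

**Further compounds**
F1 | step 7 | 7-(benzyloxy)-3-[3-(benzyloxy)-4,5-dimethoxyphenyl]-5-hydroxy-8-iodo-6-methoxy-4H-chromen-4-one | COc1cc(-c2coc3c(I)c(OCc4ccccc4)c(OC)c(O)c3c2=O)cc(OCc2ccccc2)c1OC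
F2 | step 7 | 7-(benzyloxy)-3-[3-(benzyloxy)-4,5-dimethoxyphenyl]-5-hydroxy-6-methoxy-8-(4,4,5,5-tetramethyl-1,3,2-dioxaborolan-2-yl)-4H-chromen-4-one | COc1cc(-c2coc3c(B4OC(C)(C)C(C)(C)O4)c(OCc4ccccc4)c(OC)c(O)c3c2=O)cc(OCc2ccccc2)c1OC
F3 | step 5 | rac-5,7-bis(benzyloxy)-2-[3-(benzyloxy)-4,5-dimethoxyphenyl]-6-methoxy-2,3-dihydro-4H-chromen-4-one | COc1cc(C2CC(=O)c3c(OCc4ccccc4)c(OC)c(OCc4ccccc4)cc3O2)cc(OCc2ccccc2)c1OC
F4 | step 1 | 2-acetyl-3,5-bis(benzyloxy)cyclohexa-2,5-diene-1,4-dione | CC(=O)C1=C(OCc2ccccc2)C(=O)C(OCc2ccccc2)=CC1=O
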